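Atoms are numbered C1–C30 in the order of the target SMILES. Retrosynthetic cuts, last bond first: O26–C24 (δ-lactone), C8–C27 (cyclopentane), C19=C20 and C16–C17 (cyclopentene), C10–C21 (vicinal quaternary bond), C10=C13 (lactam ring), N29–C28, C2–C30, C7–C8.
Structural handle: the quaternary carbons C10 and C21 share one bond of the cycloheptane C10–C13–C14–C15–C16–C20–C21, in which C13 lies α to C28 (a lactam carbonyl until late) and C20 can carry oxygen. That C28/C20 1,5-dicarbonyl array is the retro-aldol product of a cyclobutanol, so a [2+2] photocycloaddition of the C10=C13 lactam with a C20=C21 enol ether, followed by C13–C20 cleavage, builds the ring.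
Forward ring order: γ-lactone/pyrrolidine bicycle (vinylogous Mannich, then 5-exo radical closure), dihydropyridone (Horner–Wadsworth–Emmons), cyclobutane plus cyclopentane merged into the cycloheptanone (key step), cyclopentene (Wittig), cyclopentane C8–C9–C10–C21–C27 (aza-pinacol), δ-lactone.
Stereochemistry: C8 from (S)-tert-butanesulfinamide and C7 from the anti-selective Mannich step; C2 from the enforced cis ring fusion; C10, C21 and C13 in the key step (C7 screens one lactam face, a silylene ring locks the enol ether geometry, kinetic protonation); C16 by kinetic protonation; C27 in the SmI2 cyclisation, which also makes C8 quaternary with retention.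

Key step: step 17

Assumption: the Lewis-acid-promoted vinylogous Mannich addition follows the open transition-state model for N-sulfinyl aldimines (attack anti to the tert-butyl group of the s-cis sulfinyl imine); were the opposite facial sense to operate, (R)-2-methylpropane-2-sulfinamide would be used in the same sequence.

Step 1
Reactants: 1 4-methylfuran-2(5H)-one
Product: 2 4-methyl-2-(triisopropylsilyloxy)furan
Conditions: iPr3SiOTf, Et3N, CH2Cl2, 0 °C
Reagents that add atoms: triisopropylsilyl trifluoromethanesulfonate, CC(C)[Si](OS(=O)(=O)C(F)(F)F)(C(C)C)C(C)C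
Why: Soft enolisation at the γ-CH2 (C7) and O-silylation aromatise the butenolide to the 2-silyloxyfuran, the usual dienol ether for vinylogous Mannich reactions.

Step 2
Reactants: 3 ethyl 4-(benzyloxy)-3-oxobutanoate
Product: 4 ethyl 2-[2-(benzyloxymethyl)-1,3-dioxolan-2-yl]acetate
Conditions: HOCH2CH2OH, TsOH·H2O (cat.), toluene, reflux (Dean–Stark)
Reagents that add atoms: ethane-1,2-diol, OCCO
Why: Acid-catalysed ketalisation with azeotropic removal of water masks the C10 ketone, so that neither a β-oxo aldehyde nor a free β-amino ketone has to be handled before N-acylation.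

Step 3
Reactants: 4 ethyl 2-[2-(benzyloxymethyl)-1,3-dioxolan-2-yl]acetate
Product: 5 2-[2-(benzyloxymethyl)-1,3-dioxolan-2-yl]acetaldehyde
Conditions: iBu2AlH (1.1 equiv), CH2Cl2, −78 °C
Reagents that add atoms: none
Why: Partial ester reduction stops at the aluminium hemiacetal at −78 °C and releases the C8 aldehyde on work-up.

Step 4
Reactants: 5 2-[2-(benzyloxymethyl)-1,3-dioxolan-2-yl]acetaldehyde; 6 (S)-2-methylpropane-2-sulfinamide
Product: 7 (S,E)-N-{2-[2-(benzyloxymethyl)-1,3-dioxolan-2-yl]ethylidene}-2-methylpropane-2-sulfinamide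
Conditions: Ti(OEt)4, THF, rt
Reagents that add atoms: none
Why: Titanium-mediated condensation of the aldehyde with the sulfinamide should give the (E)-N-sulfinyl aldimine that carries the chiral auxiliary and the future N29.

Step 5
Reactants: 7 (S,E)-N-sulfinyl aldimine; 2 4-methyl-2-(triisopropylsilyloxy)furan
Product: 8 (S)-N-{(1R)-2-[2-(benzyloxymethyl)-1,3-dioxolan-2-yl]-1-[(2S)-3-methyl-5-oxo-2,5-dihydrofuran-2-yl]ethyl}-2-methylpropane-2-sulfinamide (anti adduct)
Conditions: Me3SiOTf (0.2 equiv), CH2Cl2, −78 °C
Reagents that add atoms: none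
Why: The vinylogous Mukaiyama–Mannich addition at the furan γ-carbon forms C7–C8 through an open transition state that favours the anti adduct, and attack on the imine face opposite the tert-butyl group of the sulfinyl auxiliary sets C8 (R) and with it C7 (S).

Step 6
Reactants: 8 anti sulfinamide adduct
Product: 10 (5S)-5-{(1R)-2-[2-(benzyloxymethyl)-1,3-dioxolan-2-yl]-1-[(trimethylsilylmethyl)amino]ethyl}-4-methylfuran-2(5H)-one, via amine hydrochloride 9 (not isolated)
Conditions: HCl (4 M in dioxane), MeOH, 0 °C; evaporate; Me3SiCH2OTf, iPr2NEt, CH2Cl2, 0 °C → rt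
Reagents that add atoms: (trimethylsilyl)methyl trifluoromethanesulfonate, C[Si](C)(C)COS(=O)(=O)C(F)(F)F
Why: Acidic methanolysis removes the sulfinyl group and N-alkylation of the ammonium salt as it is freed installs C30 as an α-silylamine, so the free primary amine is never stored next to the butenolide.

Step 7
Reactants: 10 α-silylamine butenolide
Product: 12 (3aS,6R,6aS)-6-[3-(benzyloxy)-2-oxopropyl]-3a-methylhexahydro-2H-furo[2,3-c]pyrrol-2-one hydrochloride, via bicyclic ketal amine 11 (not isolated)
Conditions: Ir[dF(CF3)ppy]2(dtbbpy)PF6 (1 mol%), MeOH/MeCN, blue LEDs, rt; then 2 M aqueous HCl, THF, rt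
Reagents that add atoms: water, O; hydrogen chloride, Cl
Why: Photoredox oxidation and desilylation of the α-silylamine give the N–CH2 radical, which adds 5-exo-trig to the butenolide β-carbon C2 (Giese-type cyclisation); the new ring can only be cis-fused, so C7 fixes the quaternary centre C2, and aqueous acid then unmasks the C10 ketone with the amine held as its salt.

Step 8
Reactants: 13 triethyl phosphonoacetate; 14 tert-butyl 4-bromobutanoate
Product: 15 6-tert-butyl 1-ethyl 2-(diethoxyphosphoryl)hexanedioate
Conditions: NaH, DMF, 0 → 60 °C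
Reagents that add atoms: none
Why: C-alkylation of the sodium phosphonoacetate by the primary bromide attaches C14–C16 and the C20 carboxyl to C13.

Step 9
Reactants: 15 alkylated phosphonoacetate
Product: 16 6-tert-butoxy-2-(diethoxyphosphoryl)-6-oxohexanoic acid
Conditions: LiOH, THF/H2O, 0 °C → rt; then 1 M HCl
Reagents that add atoms: lithium hydroxide, [Li+].[OH-]
Why: Saponification takes the unhindered ethyl carboxylate and leaves the tert-butyl ester and the phosphonate esters intact.

Step 10
Reactants: 12 amino ketone hydrochloride; 16 phosphono acid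
Product: 17 N29-acylated amino ketone, tert-butyl 6-{(3aS,6R,6aS)-6-[3-(benzyloxy)-2-oxopropyl]-3a-methyl-2-oxohexahydro-5H-furo[2,3-c]pyrrol-5-yl}-5-(diethoxyphosphoryl)-6-oxohexanoate (both C13 epimers)
Conditions: EDC·HCl, HOAt, iPr2NEt, CH2Cl2, 0 °C → rt
Reagents that add atoms: none
Why: Carbodiimide amide coupling acylates the secondary amine as it is released from its salt, and the two epimers at the phosphonate carbon converge in the next step.

Step 11
Reactants: 17 phosphonoacetamide ketone
Product: 18 unsaturated lactam (5,6-dihydropyridin-2(1H)-one fused through N29–C8 to the lactone-pyrrolidine; CH2OBn on C10, (CH2)3CO2tBu on C13; C2 S, C7 S, C8 R)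
Conditions: NaH, THF, 0 → 40 °C
Reagents that add atoms: none
Why: Intramolecular Horner–Wadsworth–Emmons olefination of the C10 ketone closes the six-membered lactam and gives the tetrasubstituted C10=C13 alkene, the ring allowing only one alkene geometry.

Step 12
Reactants: 18 unsaturated lactam tert-butyl ester
Product: 19 unsaturated lactam C20 carboxylic acid
Conditions: CF3CO2H, CH2Cl2, 0 °C → rt
Reagents that add atoms: none
Why: Acidolysis of the tert-butyl ester with loss of 2-methylpropene frees the C20 acid, while benzyl ether, lactone and lactam are stable to the acid.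

Step 13
Reactants: 19 unsaturated lactam C20 carboxylic acid
Product: 21 β-keto allyl ester (C20 ketone, C21 methylene, allyl ester carbon on C21), via acyl imidazolide 20 (not isolated)
Conditions: 1,1'-carbonyldiimidazole, THF, rt; then Mg(O2CCH2CO2CH2CH=CH2)2, THF, 40 °C; aqueous HCl work-up
Reagents that add atoms: magnesium bis(allyl malonate), C=CCOC(=O)CC(=O)[O-].C=CCOC(=O)CC(=O)[O-].[Mg+2]
Why: Decarboxylative Claisen acylation of the magnesium malonate half-ester by the acyl imidazolide gives the β-keto ester under near-neutral conditions and makes C21 the only doubly activated carbon of the tether.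

Step 14
Reactants: 21 β-keto allyl ester; 22 tert-butyl acrylate
Product: 24 allyl β-keto ester with C21 carrying CH2OH (C27) and CH2CH2CO2tBu (C22–C24), both C21 epimers, via Michael adduct 23 (not isolated)
Conditions: K2CO3 (0.1 equiv), THF, rt; then 37% aqueous CH2O, KHCO3 (cat.), rt
Reagents that add atoms: formaldehyde, C=O
Why: Michael addition of the β-keto ester to the acrylate and aldol hydroxymethylation of the remaining acidic position place C22–C24 and C27 on C21 regiospecifically, and the configuration of C21 is irrelevant because it becomes sp2 in step 16.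

Step 15
Reactants: 24 hydroxymethylated allyl β-keto ester
Product: 25 β-hydroxy ketone (C20 ketone; C21–H carrying CH2OH and CH2CH2CO2tBu)
Conditions: Pd(PPh3)4 (5 mol%), HCO2H, Et3N, THF, rt → 40 °C
Reagents that add atoms: none
Why: Zerovalent palladium removes the allyl group as propene (Tsuji–Trost deallylation with formate) and the resulting β-keto acid loses CO2, which leaves the ketone at C20.

Step 16
Reactants: 25 β-hydroxy ketone
Product: 26 photosubstrate, unsaturated lactam whose C13 carries a (CH2)3 tether to C20 of a 2,2-diisopropyl-4H-1,3,2-dioxasiline (C20=C21 enol ether, C21 bearing CH2CH2CO2tBu)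
Conditions: iPr2Si(OTf)2, Et3N, CH2Cl2, −78 → 0 °C
Reagents that add atoms: diisopropylsilyl bis(trifluoromethanesulfonate), CC(C)[Si](OS(=O)(=O)C(F)(F)F)(OS(=O)(=O)C(F)(F)F)C(C)C
Why: The primary C27 hydroxyl is silylated first, which tethers the second silyl triflate so that it reaches only O20, and triethylamine then removes the C21 proton under equilibrating conditions to give the more substituted endocyclic enol ether (cyclic silyl enol ether formation), whose six-membered ring holds O20 cis to C27.

Step 17
Reactants: 26 photosubstrate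
Product: 28 cycloheptanone-fused lactam (C20 ketone; C10 quaternary with CH2OBn syn to C7; C21 quaternary with CH2OH syn to C9 and CH2CH2CO2tBu syn to C11; C13–H syn to C11), via cyclobutane photoadduct 27 (not isolated)
Conditions: hν (300 nm), degassed CH2Cl2, rt; then HF·pyridine, THF, 0 °C → rt
Reagents that add atoms: none
Why: Proposed new method: direct excitation of the C10=C13 unsaturated lactam gives its triplet, which bonds C13 to C20 in a five-membered (1,5, 5-exo-trig) closure over the C14–C16 tether and then closes the four-membered ring by C10–C21 radical recombination, so the two crowded carbons are joined without any ionic bond formation; HF then frees the C20 hydroxyl, and the strained C13–C20 bond, flanked by this donor and the C28 lactam acceptor, breaks in a retro-aldol step that merges the four- and five-membered rings into the seven-membered ketone and leaves a lactam enol that is protonated at C13. The closest known reaction type is the intramolecular De Mayo sequence ([2+2] photocycloaddition of an enone or unsaturated lactam with an enol ether, then retro-aldol ring expansion), which has not been shown for a cyclobutane with four fully substituted carbons. C10 is set by addition to the lactam face that carries H8, because the C7 branch of the bicyclic lactone on C8 screens the other face. C21 is set by the six-membered silylene ring, which fixes O20 cis to C27 on the enol ether and so places C27 on the lactam side (syn to C9) and C22 syn to C11 once the two cis ring fusions are formed. C13 is set by kinetic protonation on the face of C11, the other face being covered by the new seven-membered ring. Straight rather than crossed regiochemistry is secured by the three-carbon tether, and chemoselectivity by the absence of any other group that absorbs at 300 nm.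

Step 18
Reactants: 28 cycloheptanone-fused lactam
Product: 29 C27 tert-butyldimethylsilyl ether of 28
Conditions: tBuMe2SiCl, imidazole, DMF, rt
Reagents that add atoms: tert-butyldimethylsilyl chloride, CC(C)(C)[Si](C)(C)Cl
Why: Silylation of the primary C27 hydroxyl blocks retro-aldol loss of formaldehyde from the β-hydroxy ketone in the basic steps that follow.

Step 19
Reactants: 29 silyl-protected cycloheptanone
Product: 30 C16-(3-chloropropyl) ketone (both C16 epimers)
Conditions: KN(SiMe3)2 (1.05 equiv), THF, −78 °C; ICH2CH2CH2Cl, −78 → −20 °C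
Reagents that add atoms: 1-chloro-3-iodopropane, ClCCCI
Why: The ketone can enolise only towards C16 because C21 is quaternary, and alkylation of the potassium enolate at the iodine-bearing carbon attaches C17–C19.

Step 20
Reactants: 30 C16-(3-chloropropyl) ketone (epimer mixture)
Product: 31 C16 epimer of 30 with the chloropropyl chain syn to C27 (H16 on the face of C11 and C22)
Conditions: KN(SiMe3)2 (1.2 equiv), THF, −78 → −40 °C; then AcOH, −78 °C
Reagents that add atoms: none
Why: Kinetic protonation of the re-formed C16 enolate on the face opposite the fused lactam ring and the C27 silyloxymethyl group should converge both epimers to the one required by the target.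

Step 21
Reactants: 31 chloropropyl ketone
Product: 32 phosphonium iodide (C19–PPh3+ I−)
Conditions: NaI, PPh3, MeCN, 80 °C
Reagents that add atoms: triphenylphosphine, c1ccc(cc1)P(c1ccccc1)c1ccccc1; sodium iodide, [Na+].[I-]
Why: Finkelstein exchange and quaternisation of triphenylphosphine by the primary iodide give the Wittig salt under non-basic conditions that leave C16 untouched.

Step 22
Reactants: 32 phosphonium iodide
Product: 33 cyclopentene-fused lactam (ring C16–C17–C18–C19=C20)
Conditions: KN(SiMe3)2 (1.0 equiv), THF, −78 → 60 °C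
Reagents that add atoms: none
Why: Intramolecular Wittig olefination of the C20 ketone by the C19 ylide closes the five-membered ring and can place the double bond only at C19=C20, and the ylide is too weak a base to enolise the hindered ketone, so C16 is kept.

Step 23
Reactants: 33 cyclopentene-fused lactam
Product: 34 thiolactam (C28=S)
Conditions: Lawesson's reagent (0.6 equiv), toluene, 100 °C
Reagents that add atoms: Lawesson's reagent, COc1ccc(cc1)P1(=S)SP(=S)(S1)c1ccc(OC)cc1
Why: The lactam is the most nucleophilic carbonyl group and should be thionated selectively over the lactone and the tert-butyl ester.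

Step 24
Reactants: 34 thiolactam
Product: 35 tertiary amine (C28 methylene)
Conditions: Raney Ni, THF/EtOH, rt
Reagents that add atoms: none
Why: Reductive desulfurisation turns the thiolactam into the C28 methylene without touching the esters, and the hindered trisubstituted alkene should survive short exposure at room temperature.

Step 25
Reactants: 35 tertiary amine silyl ether
Product: 36 amino alcohol (free C27–OH)
Conditions: HF·pyridine, THF, 0 °C → rt
Reagents that add atoms: none
Why: Fluoride-assisted cleavage of the silyl ether frees the C27 alcohol while esters, lactone and alkene are inert.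

Step 26
Reactants: 36 amino alcohol
Product: 37 amino aldehyde (C27 CHO)
Conditions: Dess–Martin periodinane, CH2Cl2, 0 °C → rt
Reagents that add atoms: none
Why: Hypervalent-iodine oxidation gives the neopentyl, non-enolisable C27 aldehyde without oxidising the tertiary amine.

Step 27
Reactants: 37 amino aldehyde
Product: 38 N29-oxide of 37 (oxygen anti to H8)
Conditions: mCPBA (1.0 equiv), CH2Cl2, −78 → 0 °C
Reagents that add atoms: 3-chloroperoxybenzoic acid, OOC(=O)c1cccc(Cl)c1
Why: The peracid oxidises the amine nitrogen far faster than the hindered alkene or the aldehyde, and oxygen should be delivered to the axial lone pair of the trans-fused indolizidine unit, anti to H8.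

Step 28
Reactants: 38 N-oxide
Product: 40 amino alcohol with the C8–C27 bond (C8 quaternary, C27–OH syn to C22), via iminium trifluoroacetate 39 (not isolated)
Conditions: (CF3CO)2O, CH2Cl2, 0 °C; evaporate; SmI2 (4 equiv), THF, −78 °C → rt
Reagents that add atoms: none
Why: Trifluoroacetylation of the N-oxide and anti elimination of H8, the hydrogen anti-periplanar to N–O and acidified by the C7 acyloxy group, give the more substituted C8 iminium ion (Polonovski–Potier reaction), and SmI2 then joins C8 to the C27 ketyl in a five-membered aza-pinacol closure in which C27 can reach only the former H8 face (C8 quaternary with retention) and chelation of trivalent samarium between the ketyl oxygen and the C24 ester carbonyl places O26 syn to C22.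

Step 29
Reactants: 40 amino alcohol tert-butyl ester
Product: 41 C11 benzyl ether of the target (δ-lactone closed)
Conditions: CF3CO2H, CH2Cl2, 0 °C → rt
Reagents that add atoms: none
Why: Acid cleaves the tert-butyl ester and the resulting δ-hydroxy acid lactonises under the same conditions, O26 and the C22 chain being cis on the cyclopentane.

Step 30
Reactants: 41 benzyl ether of the target
Product: 42 CNP0247797.1
Conditions: BCl3, C6HMe5, CH2Cl2, −78 → −40 °C; MeOH quench
Reagents that add atoms: none
Why: Lewis-acid debenzylation with pentamethylbenzene as cation scavenger frees the C11 alcohol without reducing the alkene or opening the lactones.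

Compound list
1 | 4-methylfuran-2(5H)-one | CC1=CC(=O)OC1 | starting material
2 | 4-methyl-2-(triisopropylsilyloxy)furan | Cc1coc(O[Si](C(C)C)(C(C)C)C(C)C)c1 | intermediate
3 | ethyl 4-(benzyloxy)-3-oxobutanoate | CCOC(=O)CC(=O)COCc1ccccc1 | starting material
4 | ethyl 2-[2-(benzyloxymethyl)-1,3-dioxolan-2-yl]acetate | CCOC(=O)CC1(COCc2ccccc2)OCCO1 | intermediate
5 | 2-[2-(benzyloxymethyl)-1,3-dioxolan-2-yl]acetaldehyde | O=CCC1(COCc2ccccc2)OCCO1 | intermediate
6 | (S)-2-methylpropane-2-sulfinamide | CC(C)(C)[S@](=O)N | starting material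
7 | (S,E)-N-{2-[2-(benzyloxymethyl)-1,3-dioxolan-2-yl]ethylidene}-2-methylpropane-2-sulfinamide | CC(C)(C)[S@](=O)/N=C/CC1(COCc2ccccc2)OCCO1 | intermediate
8 | (S)-N-{(1R)-2-[2-(benzyloxymethyl)-1,3-dioxolan-2-yl]-1-[(2S)-3-methyl-5-oxo-2,5-dihydrofuran-2-yl]ethyl}-2-methylpropane-2-sulfinamide | CC1=CC(=O)O[C@@H]1[C@@H](CC2(COCc3ccccc3)OCCO2)N[S@@](=O)C(C)(C)C | intermediate
9 | hydrochloride of the primary amine from 8 (C7 S, C8 R; not isolated) | CC1=CC(=O)O[C@@H]1[C@@H](CC2(COCc3ccccc3)OCCO2)[NH3+].[Cl-] | intermediate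
10 | (5S)-5-{(1R)-2-[2-(benzyloxymethyl)-1,3-dioxolan-2-yl]-1-[(trimethylsilylmethyl)amino]ethyl}-4-methylfuran-2(5H)-one | CC1=CC(=O)O[C@@H]1[C@@H](CC2(COCc3ccccc3)OCCO2)NC[Si](C)(C)C | intermediate
11 | (3aS,6R,6aS)-6-{[2-(benzyloxymethyl)-1,3-dioxolan-2-yl]methyl}-3a-methylhexahydro-2H-furo[2,3-c]pyrrol-2-one (not isolated) | C[C@@]12CC(=O)O[C@@H]1[C@@H](CC3(COCc4ccccc4)OCCO3)NC2 | intermediate
12 | (3aS,6R,6aS)-6-[3-(benzyloxy)-2-oxopropyl]-3a-methylhexahydro-2H-furo[2,3-c]pyrrol-2-one hydrochloride | C[C@@]12CC(=O)O[C@@H]1[C@@H](CC(=O)COCc3ccccc3)[NH2+]C2.[Cl-] | intermediate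
13 | triethyl phosphonoacetate | CCOC(=O)CP(=O)(OCC)OCC | starting material
14 | tert-butyl 4-bromobutanoate | CC(C)(C)OC(=O)CCCBr | starting material
15 | 6-tert-butyl 1-ethyl 2-(diethoxyphosphoryl)hexanedioate | CCOC(=O)C(CCCC(=O)OC(C)(C)C)P(=O)(OCC)OCC | intermediate
16 | 6-tert-butoxy-2-(diethoxyphosphoryl)-6-oxohexanoic acid | OC(=O)C(CCCC(=O)OC(C)(C)C)P(=O)(OCC)OCC | intermediate
17 | tert-butyl 6-{(3aS,6R,6aS)-6-[3-(benzyloxy)-2-oxopropyl]-3a-methyl-2-oxohexahydro-5H-furo[2,3-c]pyrrol-5-yl}-5-(diethoxyphosphoryl)-6-oxohexanoate (both C13 epimers) | C[C@@]12CC(=O)O[C@@H]1[C@@H](CC(=O)COCc3ccccc3)N(C2)C(=O)C(CCCC(=O)OC(C)(C)C)P(=O)(OCC)OCC | intermediate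
18 | unsaturated lactam: N29–C8-fused 5,6-dihydropyridin-2(1H)-one, C10 CH2OBn, C13 (CH2)3CO2tBu (C2 S, C7 S, C8 R) | C[C@@]12CC(=O)O[C@@H]1[C@H]3CC(COCc4ccccc4)=C(CCCC(=O)OC(C)(C)C)C(=O)N3C2 | intermediate
19 | C20 carboxylic acid of 18 | C[C@@]12CC(=O)O[C@@H]1[C@H]3CC(COCc4ccccc4)=C(CCCC(=O)O)C(=O)N3C2 | intermediate
20 | C20 acyl imidazolide of 19 (not isolated) | C[C@@]12CC(=O)O[C@@H]1[C@H]3CC(COCc4ccccc4)=C(CCCC(=O)n4ccnc4)C(=O)N3C2 | intermediate
21 | β-keto allyl ester (C20 ketone, C21H2, allyl ester) | C[C@@]12CC(=O)O[C@@H]1[C@H]3CC(COCc4ccccc4)=C(CCCC(=O)CC(=O)OCC=C)C(=O)N3C2 | intermediate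
22 | tert-butyl acrylate | C=CC(=O)OC(C)(C)C | starting material
23 | Michael adduct of 21, C21–H carrying CH2CH2CO2tBu (C21 epimers; not isolated) | C[C@@]12CC(=O)O[C@@H]1[C@H]3CC(COCc4ccccc4)=C(CCCC(=O)C(CCC(=O)OC(C)(C)C)C(=O)OCC=C)C(=O)N3C2 | intermediate
24 | allyl β-keto ester with C21 carrying CH2OH and CH2CH2CO2tBu (C21 epimers) | C[C@@]12CC(=O)O[C@@H]1[C@H]3CC(COCc4ccccc4)=C(CCCC(=O)C(CO)(CCC(=O)OC(C)(C)C)C(=O)OCC=C)C(=O)N3C2 | intermediate
25 | β-hydroxy ketone (C20 ketone, C21–H with CH2OH and CH2CH2CO2tBu; C21 epimers) | C[C@@]12CC(=O)O[C@@H]1[C@H]3CC(COCc4ccccc4)=C(CCCC(=O)C(CO)CCC(=O)OC(C)(C)C)C(=O)N3C2 | intermediate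
26 | photosubstrate: unsaturated lactam tethered through C14–C16 to C20 of the 2,2-diisopropyl-4H-1,3,2-dioxasiline (C20=C21) | C[C@@]12CC(=O)O[C@@H]1[C@H]3CC(COCc4ccccc4)=C(CCCC4=C(CCC(=O)OC(C)(C)C)CO[Si](C(C)C)(C(C)C)O4)C(=O)N3C2 | intermediate
27 | cyclobutane photoadduct (bonds C10–C21 and C13–C20 on the H8 face, silylene intact; not isolated) | C[C@@]12CC(=O)O[C@@H]1[C@H]3C[C@@]4(COCc5ccccc5)[C@@]5(CCC[C@]5(O[Si](C(C)C)(C(C)C)OC6)[C@]46CCC(=O)OC(C)(C)C)C(=O)N3C2 | intermediate
28 | cycloheptanone-fused lactam (C20 ketone; C10 CH2OBn syn to C7; C21 CH2OH syn to C9, CH2CH2CO2tBu syn to C11; H13 syn to C11) | C[C@@]12CC(=O)O[C@@H]1[C@H]3C[C@@]4(COCc5ccccc5)[C@H](CCCC(=O)[C@]4(CO)CCC(=O)OC(C)(C)C)C(=O)N3C2 | intermediate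
29 | C27 tert-butyldimethylsilyl ether of 28 | C[C@@]12CC(=O)O[C@@H]1[C@H]3C[C@@]4(COCc5ccccc5)[C@H](CCCC(=O)[C@]4(CO[Si](C)(C)C(C)(C)C)CCC(=O)OC(C)(C)C)C(=O)N3C2 | intermediate
30 | C16-(3-chloropropyl) derivative of 29 (both C16 epimers) | C[C@@]12CC(=O)O[C@@H]1[C@H]3C[C@@]4(COCc5ccccc5)[C@H](CCC(CCCCl)C(=O)[C@]4(CO[Si](C)(C)C(C)(C)C)CCC(=O)OC(C)(C)C)C(=O)N3C2 | intermediate
31 | C16 epimer of 30 with the chloropropyl chain syn to C27 | C[C@@]12CC(=O)O[C@@H]1[C@H]3C[C@@]4(COCc5ccccc5)[C@H](CC[C@@H](CCCCl)C(=O)[C@]4(CO[Si](C)(C)C(C)(C)C)CCC(=O)OC(C)(C)C)C(=O)N3C2 | intermediate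
32 | triphenylphosphonium iodide from 31 (C19–PPh3+) | C[C@@]12CC(=O)O[C@@H]1[C@H]3C[C@@]4(COCc5ccccc5)[C@H](CC[C@@H](CCC[P+](c5ccccc5)(c5ccccc5)c5ccccc5)C(=O)[C@]4(CO[Si](C)(C)C(C)(C)C)CCC(=O)OC(C)(C)C)C(=O)N3C2.[I-] | intermediate
33 | cyclopentene-fused lactam (C19=C20; C17 syn to C27) | C[C@@]12CC(=O)O[C@@H]1[C@H]3C[C@@]4(COCc5ccccc5)[C@H](CC[C@H]5CCC=C5[C@]4(CO[Si](C)(C)C(C)(C)C)CCC(=O)OC(C)(C)C)C(=O)N3C2 | intermediate
34 | thiolactam of 33 (C28=S) | C[C@@]12CC(=O)O[C@@H]1[C@H]3C[C@@]4(COCc5ccccc5)[C@H](CC[C@H]5CCC=C5[C@]4(CO[Si](C)(C)C(C)(C)C)CCC(=O)OC(C)(C)C)C(=S)N3C2 | intermediate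
35 | tertiary amine (C28 methylene), C27 silyl ether | C[C@@]12CC(=O)O[C@@H]1[C@H]3C[C@@]4(COCc5ccccc5)[C@H](CC[C@H]5CCC=C5[C@]4(CO[Si](C)(C)C(C)(C)C)CCC(=O)OC(C)(C)C)CN3C2 | intermediate
36 | amino alcohol (C27–OH) | C[C@@]12CC(=O)O[C@@H]1[C@H]3C[C@@]4(COCc5ccccc5)[C@H](CC[C@H]5CCC=C5[C@]4(CO)CCC(=O)OC(C)(C)C)CN3C2 | intermediate
37 | amino aldehyde (C27 CHO) | C[C@@]12CC(=O)O[C@@H]1[C@H]3C[C@@]4(COCc5ccccc5)[C@H](CC[C@H]5CCC=C5[C@]4(C=O)CCC(=O)OC(C)(C)C)CN3C2 | intermediate
38 | N29-oxide of 37 (oxygen anti to H8) | C[C@@]12CC(=O)O[C@@H]1[C@H]3C[C@@]4(COCc5ccccc5)[C@H](CC[C@H]5CCC=C5[C@]4(C=O)CCC(=O)OC(C)(C)C)C[N@+]3([O-])C2 | intermediate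
39 | C8=N29 iminium trifluoroacetate (not isolated) | C[C@@]12CC(=O)O[C@@H]1C=3C[C@@]4(COCc5ccccc5)[C@H](CC[C@H]5CCC=C5[C@]4(C=O)CCC(=O)OC(C)(C)C)C[N+]3C2.[O-]C(=O)C(F)(F)F | intermediate
40 | amino alcohol with the C8–C27 bond (C27–OH syn to C22; tert-butyl ester, benzyl ether) | C[C@@]12CC(=O)O[C@@H]1[C@]13C[C@@]4(COCc5ccccc5)[C@H](CC[C@H]5CCC=C5[C@@]4(CCC(=O)OC(C)(C)C)[C@@H]1O)CN3C2 | intermediate
41 | C11 benzyl ether of the target | C[C@@]12CC(=O)O[C@@H]1[C@]13C[C@@]4(COCc5ccccc5)[C@H](CC[C@H]5CCC=C5[C@]45CCC(=O)O[C@H]15)CN3C2 | intermediate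
42 | CNP0247797.1 | C[C@@]12CC(=O)O[C@@H]1[C@]13C[C@@]4(CO)[C@H](CC[C@H]5CCC=C5[C@]45CCC(=O)O[C@H]15)CN3C2 | target

Total step count: 30. Longest linear sequence: 27 steps (from 3 to 42: steps 2–7 and 10–30).

Steps most likely to fail

Step 17. The 1,4-diradical formed after the first bond may revert or cleave instead of closing a cyclobutane with four fully substituted carbons, or the photoadduct may resist fragmentation at the lactam. The fallback uses known chemistry, sets out from 21 and returns at 28; only one quaternary centre is made photochemically and the second by Michael addition. The acrylate is left out of step 14, so single hydroxymethylation of 21 would give the allyl 2-(hydroxymethyl)-3-oxo ester F1, and decarboxylation as in step 15 the 1-hydroxy-3-ketone F2. Silylene formation as in step 16 would give the trisubstituted cyclic silyl enol ether F3. Irradiation would give the cyclobutane F4, which has three fully substituted carbons and lies within the documented range of the De Mayo sequence, and fluoride-triggered retro-aldol would give the cycloheptanone F5 with C21 still bearing hydrogen. Dess–Martin oxidation would give the 2-formyl ketone F6. Its triethylamine-catalysed Michael addition to tert-butyl acrylate 22 would create the C21 quaternary centre on the face opposite the lactam ring, giving the quaternary formyl ketone F7. Aldehyde-selective reduction (NaBH4, −78 °C) would then return to 28.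

Step 28. Elimination in the Polonovski–Potier stage may remove a hydrogen from C28 or C30 instead of H8, or the iminium ion and the aldehyde may be reduced separately instead of coupling. The fallback inverts the polarity at C8, sets out from 36 and returns at 40. Opening of the γ-lactone with MeNH(OMe)·HCl/AlMe3 would give the Weinreb amide diol F8. Dess–Martin oxidation of both alcohols would give the keto aldehyde F9, in which only C8 can enolise. Intramolecular aldol addition of the C8 enolate to the C27 aldehyde (LiN(SiMe3)2, THF, −78 °C) would close the cyclopentane on the same face and give the aldol F10. NaBH4 would reduce the C7 ketone from the methyl side to the hydroxy amide F11, and TsOH would close the γ-lactone with loss of N,O-dimethylhydroxylamine to reach 40.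

Step 20. Protonation of the C16 enolate may show poor or reversed facial selectivity. The fallback gives up kinetic control, sets out from 30 and returns at 31: the C16 epimers of 30 are separated by chromatography, 31 is carried on, and the unwanted epimer is re-equilibrated thermodynamically (catalytic DBU, toluene) and separated again. No new compound is involved.

Further compounds
F1 | step 17 | allyl 2-(hydroxymethyl)-3-oxo ester from 21 (C21 bearing H, CH2OH and CO2allyl) | C[C@@]12CC(=O)O[C@@H]1[C@H]3CC(COCc4ccccc4)=C(CCCC(=O)C(CO)C(=O)OCC=C)C(=O)N3C2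
F2 | step 17 | 1-hydroxy-3-ketone (C20 ketone, C21H2, C27H2OH) | C[C@@]12CC(=O)O[C@@H]1[C@H]3CC(COCc4ccccc4)=C(CCCC(=O)CCO)C(=O)N3C2
F3 | step 17 | trisubstituted cyclic silyl enol ether (C20=C21H in the 2,2-diisopropyl-4H-1,3,2-dioxasiline) | C[C@@]12CC(=O)O[C@@H]1[C@H]3CC(COCc4ccccc4)=C(CCCC4=CCO[Si](C(C)C)(C(C)C)O4)C(=O)N3C2
F4 | step 17 | cyclobutane photoadduct with C21–H (not isolated) | C[C@@]12CC(=O)O[C@@H]1[C@H]3C[C@@]4(COCc5ccccc5)[C@@]5(CCC[C@]5(O[Si](C(C)C)(C(C)C)OC6)[C@H]46)C(=O)N3C2
F5 | step 17 | cycloheptanone with C21–H carrying CH2OH (C21 epimerisable) | C[C@@]12CC(=O)O[C@@H]1[C@H]3C[C@@]4(COCc5ccccc5)[C@H](CCCC(=O)C4CO)C(=O)N3C2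
F6 | step 17 | 2-formyl cycloheptanone (C27 CHO on C21, enolisable) | C[C@@]12CC(=O)O[C@@H]1[C@H]3C[C@@]4(COCc5ccccc5)[C@H](CCCC(=O)C4C=O)C(=O)N3C2
F7 | step 17 | quaternary formyl ketone (C21 with CHO syn to C9 and CH2CH2CO2tBu syn to C11) | C[C@@]12CC(=O)O[C@@H]1[C@H]3C[C@@]4(COCc5ccccc5)[C@H](CCCC(=O)[C@]4(C=O)CCC(=O)OC(C)(C)C)C(=O)N3C2
F8 | step 28 | Weinreb amide diol (lactone of 36 opened; C7–OH and C27–OH free) | C[C@@]2(CC(=O)N(C)OC)[C@H](O)[C@H]3C[C@@]4(COCc5ccccc5)[C@H](CC[C@H]5CCC=C5[C@]4(CO)CCC(=O)OC(C)(C)C)CN3C2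
F9 | step 28 | keto aldehyde (C7 ketone, C27 aldehyde) | C[C@@]2(CC(=O)N(C)OC)C(=O)[C@H]3C[C@@]4(COCc5ccccc5)[C@H](CC[C@H]5CCC=C5[C@]4(C=O)CCC(=O)OC(C)(C)C)CN3C2
F10 | step 28 | aldol product (C8–C27 bond, C27–OH, C7 ketone) | C[C@@]2(CC(=O)N(C)OC)C(=O)[C@]13C[C@@]4(COCc5ccccc5)[C@H](CC[C@H]5CCC=C5[C@@]4(CCC(=O)OC(C)(C)C)[C@@H]1O)CN3C2
F11 | step 28 | hydroxy Weinreb amide after C7 reduction (C7–OH, C27–OH, C8–C27 bond) | C[C@@]2(CC(=O)N(C)OC)[C@H](O)[C@]13C[C@@]4(COCc5ccccc5)[C@H](CC[C@H]5CCC=C5[C@@]4(CCC(=O)OC(C)(C)C)[C@@H]1O)CN3C2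
F0 | step 20 | none | none
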